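**Plan**
Numbering used: lactone C1(=O)–O2–C3(syringyl)–C3a–C6a; tetrahydrofuran C3a–C4H2–O5–C6(guaiacyl)–C6a.
Retrosynthesis: first the two phenolic O–Si bonds; then, in one operation, the lactone C1–C6a bond and the C6–aryl bond, leading to cesium oxalate 17 of a 3-(α-hydroxybenzyl)-2,3-dihydrofuran and aryl bromide 19; then the O5–C6=C6a enol ether back to a lactol made from an allyl group; last the C3–C3a bond by an Evans aldol.
Enabling feature: C1 hangs on O2, O2 on C3, C3 on C3a, and C3a is next to C6a, so C1 is homoallylic to a C6a=C6 double bond; C6 is α to ring oxygen O5. The C6–C6a edge of the tetrahydrofuran can therefore be a cyclic enol ether that takes an O-bound alkoxycarbonyl radical at C6a and hands an α-oxy radical at C6 to nickel for arylation.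
Forward: aldol, then the tetrahydrofuran ring as a 2,3-dihydrofuran (ring 1), then the oxalate, then the cascade that closes the lactone (ring 2) and attaches the guaiacyl ring, then desilylation.
Stereochemistry: C3 and C3a from the Evans syn-aldol with (S)-4-benzyloxazolidinone; C6a from the enforced cis ring fusion; C6 from C–C bond formation on the convex face.

Key step: step 12

Remark: diol 10, lactol 12 and mesylate 13 are mixtures at centres that are destroyed in steps 6 and 7, which has no consequence for the route.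

Step 1
Reactants: 1 syringaldehyde
Product: 2 3,5-dimethoxy-4-(triisopropylsilyloxy)benzaldehyde
Conditions: TIPSCl, imidazole, DMF, rt to 40 °C
Reagents that add atoms: triisopropylsilyl chloride, CC(C)[Si](Cl)(C(C)C)C(C)C
Why: Imidazole-promoted O-silylation of the phenol (silyl ether formation); the hindered aryl TIPS ether should survive every later step and come off with buffered fluoride at the end.

Step 2
Reactants: 3 (S)-4-benzyl-1,3-oxazolidin-2-one; 4 pent-4-enoyl chloride
Product: 5 (S)-4-benzyl-3-(pent-4-enoyl)-1,3-oxazolidin-2-one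
Conditions: n-BuLi, THF, −78 °C; then 4, −78 to 0 °C
Reagents that add atoms: none
Why: N-Acylation of the lithiated Evans oxazolidinone by the acid chloride (standard auxiliary loading); the auxiliary stereocentre is untouched.

Step 3
Reactants: 5 (S)-4-benzyl-3-(pent-4-enoyl)-1,3-oxazolidin-2-one; 2 3,5-dimethoxy-4-(triisopropylsilyloxy)benzaldehyde
Product: 7 (4S)-4-benzyl-3-{(2S)-2-[(S)-hydroxy(3,5-dimethoxy-4-triisopropylsilyloxyphenyl)methyl]pent-4-enoyl}-1,3-oxazolidin-2-one, via Z-boron enolate 6 (not isolated)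
Conditions: Bu2BOTf, i-Pr2NEt, CH2Cl2, 0 °C; then 2, −78 to 0 °C; H2O2, pH 7 buffer, MeOH
Reagents that add atoms: none
Why: Evans boron syn-aldol: Z-enolate 6 adds through a chair Zimmerman–Traxler transition state on the face away from the benzyl group, which should set both new centres as the (2S,3S)-syn adduct, that is C3 and C3a of the target.

Step 4
Reactants: 7 syn-aldol adduct
Product: 8 (4S)-4-benzyl-3-{(2S)-2-[(S)-(3,5-dimethoxy-4-triisopropylsilyloxyphenyl)(triethylsilyloxy)methyl]pent-4-enoyl}-1,3-oxazolidin-2-one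
Conditions: TESOTf, 2,6-lutidine, CH2Cl2, −78 to 0 °C
Reagents that add atoms: triethylsilyl trifluoromethanesulfonate, CC[Si](CC)(CC)OS(=O)(=O)C(F)(F)F
Why: Silyl ether formation with the silyl triflate; masking the benzylic hydroxyl ensures that only the primary hydroxyl can close the lactol in step 6.

Step 5
Reactants: 8 triethylsilyl-protected aldol adduct
Product: 9 (2R)-2-[(S)-(3,5-dimethoxy-4-triisopropylsilyloxyphenyl)(triethylsilyloxy)methyl]pent-4-en-1-ol
Conditions: LiBH4, MeOH (1 equiv), THF, 0 °C
Reagents that add atoms: none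
Why: Reductive cleavage of the N-acyloxazolidinone with lithium borohydride to the primary alcohol, with release of auxiliary 3; no stereocentre is touched.

Step 6
Reactants: 9 homoallylic primary alcohol
Product: 12 (4R)-4-[(S)-(3,5-dimethoxy-4-triisopropylsilyloxyphenyl)(triethylsilyloxy)methyl]oxolan-2-ol, via diol 10 (not isolated), via hydroxy aldehyde 11 (not isolated)
Conditions: OsO4 (cat.), NaIO4, 2,6-lutidine, dioxane/H2O, rt
Reagents that add atoms: osmium tetroxide, O=[Os](=O)(=O)=O (catalytic oxygen carrier); sodium periodate, [Na+].[O-]I(=O)(=O)=O (terminal oxygen source)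
Why: Lemieux–Johnson oxidative cleavage (catalytic dihydroxylation, periodate glycol cleavage) shortens the allyl group to an aldehyde without exposing the electron-rich arene to ozone, and 11 should close at once to the five-membered lactol with the only free hydroxyl.

Step 7
Reactants: 12 lactol
Product: 14 triethyl{(S)-[(3R)-2,3-dihydrofuran-3-yl](3,5-dimethoxy-4-triisopropylsilyloxyphenyl)methoxy}silane, via anomeric mesylate 13 (not isolated)
Conditions: MsCl, Et3N, CH2Cl2, −40 °C to reflux
Reagents that add atoms: none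
Why: Lactol dehydration by anomeric sulfonylation and base-induced elimination (the furanoid glycal method); the only β-hydrogens are on the ring CH2, so the 2,3-dihydrofuran with the C3a centre intact should result.

Step 8
Reactants: 14 dihydrofuran triethylsilyl ether
Product: 15 (S)-[(3R)-2,3-dihydrofuran-3-yl](3,5-dimethoxy-4-triisopropylsilyloxyphenyl)methanol
Conditions: HF·pyridine, pyridine (excess), THF, 0 °C
Reagents that add atoms: none
Why: Fluoride-mediated desilylation under acid-buffered conditions, in which an alkyl triethylsilyl ether is cleaved much faster than a hindered aryl triisopropylsilyl ether, while excess pyridine keeps the enol ether unprotonated.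

Step 9
Reactants: 15 dihydrofuranyl carbinol
Product: 16 (S)-[(3R)-2,3-dihydrofuran-3-yl](3,5-dimethoxy-4-triisopropylsilyloxyphenyl)methyl methyl oxalate
Conditions: ClC(O)CO2Me, Et3N, DMAP (cat.), CH2Cl2, 0 °C
Reagents that add atoms: methyl chlorooxoacetate, COC(=O)C(Cl)=O
Why: DMAP-catalysed O-acylation of the secondary alcohol with the oxalyl half-ester chloride under basic conditions that the enol ether tolerates.

Step 10
Reactants: 16 mixed methyl oxalate
Product: 17 cesium (S)-[(3R)-2,3-dihydrofuran-3-yl](3,5-dimethoxy-4-triisopropylsilyloxyphenyl)methyl oxalate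
Conditions: CsOH·H2O (1.0 equiv), THF/H2O, 0 °C to rt; concentrate
Reagents that add atoms: cesium hydroxide, [Cs+].[OH-]
Why: Saponification of the unhindered methyl ester of the mixed oxalate with one equivalent of hydroxide, which should leave the hindered benzylic ester and the aryl silyl ether intact and give the carboxylate needed for single-electron oxidation.

Step 11
Reactants: 18 4-bromo-2-methoxyphenol
Product: 19 (4-bromo-2-methoxyphenoxy)triisopropylsilane
Conditions: TIPSCl, imidazole, DMF, rt
Reagents that add atoms: triisopropylsilyl chloride, CC(C)[Si](Cl)(C(C)C)C(C)C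
Why: Imidazole-promoted O-silylation of the phenol gives the aryl bromide coupling partner in the same protected form as the other ring.

Step 12
Reactants: 17 cesium oxalate; 19 (4-bromo-2-methoxyphenoxy)triisopropylsilane
Product: 22 (3S,3aR,6S,6aS)-3-[3,5-dimethoxy-4-(triisopropylsilyloxy)phenyl]-6-[3-methoxy-4-(triisopropylsilyloxy)phenyl]tetrahydro-1H,3H-furo[3,4-c]furan-1-one, via alkoxycarbonyl radical 20 (not isolated), via bicyclic α-oxy radical 21 (not isolated)
Conditions: [Ir{dF(CF3)ppy}2(dtbbpy)]PF6 (cat.), NiBr2·dtbbpy (cat.), 19 (1.5 equiv), 1,4-dioxane/DMSO, blue LEDs, 25 °C, degassed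
Reagents that add atoms: none
Why: Photoexcited Ir(III) oxidises the carboxylate of 17, loss of CO2 gives alkoxycarbonyl radical 20, this adds to the enol ether β-carbon (C6a) to close the γ-lactone and leave α-oxy radical 21 at C6, and 21 is captured by the aryl–nickel species formed from 19, with reductive elimination from Ni(III) making the C6–aryl bond and Ir(II) returning nickel to its low-valent state. The closest known reaction type is the alkoxycarbonyl-radical cyclisation/nickel cross-coupling cascade of homoallylic cesium oxalates with aryl bromides under photoredox–nickel dual catalysis, applied here to a cyclic enol ether acceptor. The lactone closes in the 5-exo-trig mode onto an endocyclic double bond, so the new bicyclo[3.3.0] system can only be cis-fused and C6a is fixed by C3a, the carbon that carries the tether. C6 is set by approach of nickel to the convex (exo) face of cis-fused radical 21, anti to the C6a–C1 bond, which places the guaiacyl group exo as in the target. The step needs ring closure to outrun loss of a second CO2 from the benzylic alkoxycarbonyl radical and direct aryl ester formation at nickel; the intramolecular 5-exo addition to a double bond held three atoms away, run at 25 °C, should secure this, and 6-endo attack at C6 would require a bridged ring.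

Step 13
Reactants: 22 bis-silylated furofuranone
Product: 23 (3S,3aR,6S,6aS)-3-(4-hydroxy-3,5-dimethoxyphenyl)-6-(4-hydroxy-3-methoxyphenyl)tetrahydro-1H,3H-furo[3,4-c]furan-1-one (CNP0142585.1)
Conditions: TBAF, AcOH (1:1), THF, 0 °C
Reagents that add atoms: none
Why: Fluoride-mediated cleavage of both aryl silyl ethers; acetic acid keeps the phenoxide concentration low so that the p-hydroxybenzylic C–O bonds at C3 and C6 should not open through quinone methides, and no stereocentre is touched.

**Compound list**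
1 | syringaldehyde (4-hydroxy-3,5-dimethoxybenzaldehyde) | COc1cc(C=O)cc(OC)c1O | starting material
2 | 3,5-dimethoxy-4-(triisopropylsilyloxy)benzaldehyde | COc1cc(C=O)cc(OC)c1O[Si](C(C)C)(C(C)C)C(C)C | intermediate
3 | (S)-4-benzyl-1,3-oxazolidin-2-one | O=C1N[C@@H](Cc2ccccc2)CO1 | starting material
4 | pent-4-enoyl chloride | C=CCCC(Cl)=O | starting material
5 | (S)-4-benzyl-3-(pent-4-enoyl)-1,3-oxazolidin-2-one | C=CCCC(=O)N1[C@@H](Cc2ccccc2)COC1=O | intermediate
6 | (Z)-dibutylboron enolate of 5 | C=CC/C=C(\OB(CCCC)CCCC)N1[C@@H](Cc2ccccc2)COC1=O | intermediate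
7 | (4S)-4-benzyl-3-{(2S)-2-[(S)-hydroxy(3,5-dimethoxy-4-triisopropylsilyloxyphenyl)methyl]pent-4-enoyl}-1,3-oxazolidin-2-one | C=CC[C@@H]([C@H](O)c1cc(OC)c(O[Si](C(C)C)(C(C)C)C(C)C)c(OC)c1)C(=O)N1[C@@H](Cc2ccccc2)COC1=O | intermediate
8 | (4S)-4-benzyl-3-{(2S)-2-[(S)-(3,5-dimethoxy-4-triisopropylsilyloxyphenyl)(triethylsilyloxy)methyl]pent-4-enoyl}-1,3-oxazolidin-2-one | C=CC[C@@H]([C@H](O[Si](CC)(CC)CC)c1cc(OC)c(O[Si](C(C)C)(C(C)C)C(C)C)c(OC)c1)C(=O)N1[C@@H](Cc2ccccc2)COC1=O | intermediate
9 | (2R)-2-[(S)-(3,5-dimethoxy-4-triisopropylsilyloxyphenyl)(triethylsilyloxy)methyl]pent-4-en-1-ol | C=CC[C@@H]([C@H](O[Si](CC)(CC)CC)c1cc(OC)c(O[Si](C(C)C)(C(C)C)C(C)C)c(OC)c1)CO | intermediate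
10 | (4R)-4-[(S)-(3,5-dimethoxy-4-triisopropylsilyloxyphenyl)(triethylsilyloxy)methyl]pentane-1,2,5-triol (C2 epimers) | OCC(O)C[C@@H]([C@H](O[Si](CC)(CC)CC)c1cc(OC)c(O[Si](C(C)C)(C(C)C)C(C)C)c(OC)c1)CO | intermediate
11 | (3R)-4-hydroxy-3-[(S)-(3,5-dimethoxy-4-triisopropylsilyloxyphenyl)(triethylsilyloxy)methyl]butanal | O=CC[C@@H]([C@H](O[Si](CC)(CC)CC)c1cc(OC)c(O[Si](C(C)C)(C(C)C)C(C)C)c(OC)c1)CO | intermediate
12 | (4R)-4-[(S)-(3,5-dimethoxy-4-triisopropylsilyloxyphenyl)(triethylsilyloxy)methyl]oxolan-2-ol (anomers) | OC1C[C@@H]([C@H](O[Si](CC)(CC)CC)c2cc(OC)c(O[Si](C(C)C)(C(C)C)C(C)C)c(OC)c2)CO1 | intermediate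
13 | (4R)-4-[(S)-(3,5-dimethoxy-4-triisopropylsilyloxyphenyl)(triethylsilyloxy)methyl]oxolan-2-yl methanesulfonate (anomers) | CS(=O)(=O)OC1C[C@@H]([C@H](O[Si](CC)(CC)CC)c2cc(OC)c(O[Si](C(C)C)(C(C)C)C(C)C)c(OC)c2)CO1 | intermediate
14 | triethyl{(S)-[(3R)-2,3-dihydrofuran-3-yl](3,5-dimethoxy-4-triisopropylsilyloxyphenyl)methoxy}silane | C1=C[C@@H]([C@H](O[Si](CC)(CC)CC)c2cc(OC)c(O[Si](C(C)C)(C(C)C)C(C)C)c(OC)c2)CO1 | intermediate
15 | (S)-[(3R)-2,3-dihydrofuran-3-yl](3,5-dimethoxy-4-triisopropylsilyloxyphenyl)methanol | C1=C[C@@H]([C@H](O)c2cc(OC)c(O[Si](C(C)C)(C(C)C)C(C)C)c(OC)c2)CO1 | intermediate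
16 | (S)-[(3R)-2,3-dihydrofuran-3-yl](3,5-dimethoxy-4-triisopropylsilyloxyphenyl)methyl methyl oxalate | C1=C[C@@H]([C@H](OC(=O)C(=O)OC)c2cc(OC)c(O[Si](C(C)C)(C(C)C)C(C)C)c(OC)c2)CO1 | intermediate
17 | cesium (S)-[(3R)-2,3-dihydrofuran-3-yl](3,5-dimethoxy-4-triisopropylsilyloxyphenyl)methyl oxalate | C1=C[C@@H]([C@H](OC(=O)C(=O)[O-])c2cc(OC)c(O[Si](C(C)C)(C(C)C)C(C)C)c(OC)c2)CO1.[Cs+] | intermediate
18 | 4-bromo-2-methoxyphenol | COc1cc(Br)ccc1O | starting material
19 | (4-bromo-2-methoxyphenoxy)triisopropylsilane | COc1cc(Br)ccc1O[Si](C(C)C)(C(C)C)C(C)C | intermediate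
20 | alkoxycarbonyl radical from 17 (carbonyl-centred, on the benzylic oxygen) | C1=C[C@@H]([C@H](O[C]=O)c2cc(OC)c(O[Si](C(C)C)(C(C)C)C(C)C)c(OC)c2)CO1 | intermediate
21 | cis-fused 1-oxo-3-aryl-tetrahydrofuro[3,4-c]furan-6-yl radical (configuration at C3, C3a, C6a as in 22) | [CH]1OC[C@H]2[C@@H]1C(=O)O[C@@H]2c1cc(OC)c(O[Si](C(C)C)(C(C)C)C(C)C)c(OC)c1 | intermediate
22 | (3S,3aR,6S,6aS)-3-[3,5-dimethoxy-4-(triisopropylsilyloxy)phenyl]-6-[3-methoxy-4-(triisopropylsilyloxy)phenyl]tetrahydro-1H,3H-furo[3,4-c]furan-1-one | COc1cc([C@H]2OC[C@H]3[C@@H]2C(=O)O[C@@H]3c2cc(OC)c(O[Si](C(C)C)(C(C)C)C(C)C)c(OC)c2)ccc1O[Si](C(C)C)(C(C)C)C(C)C | intermediate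
23 | (3S,3aR,6S,6aS)-3-(4-hydroxy-3,5-dimethoxyphenyl)-6-(4-hydroxy-3-methoxyphenyl)tetrahydro-1H,3H-furo[3,4-c]furan-1-one | COc1cc([C@H]2OC[C@H]3[C@@H]2C(=O)O[C@@H]3c2cc(OC)c(O)c(OC)c2)ccc1O | target

**Totals and risks**
Total step count: 13. Longest linear sequence: 11 (steps 1, 3, 4, 5, 6, 7, 8, 9, 10, 12, 13).

Most likely to fail, step 12: the benzylic alkoxycarbonyl radical may lose a second CO2 before it cyclises, the electron-rich arenes or the enol ether may be oxidised in competition with the carboxylate, or nickel may deliver the aryl group with poor facial selectivity. The fallback sets out from lactol 12 and returns at 22; in it the former lactol carbon becomes C1 and the aldehyde carbon of the guaiacyl partner becomes C6. Oxidation of 12 (TEMPO, PhI(OAc)2) should give γ-lactone F1. Its lithium enolate (LiHMDS, THF, −78 °C) should add to 3-methoxy-4-(triisopropylsilyloxy)benzaldehyde F2 (from vanillin and TIPSCl) anti to the ring substituent to give hydroxybenzyl lactone F3. Acid (CSA in MeOH to remove the triethylsilyl group, then BF3·OEt2 in CH2Cl2) should move the lactone to the benzylic oxygen and close the tetrahydrofuran by attack of the released primary hydroxyl on the 4-silyloxybenzylic cation from the exo face. The anti aldol geometry allows only the required cis-fused ring system.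

Second, step 8: the acidic fluoride medium may protonate the enol ether (hydration or oligomerisation), or an aryl silyl ether may be lost with the alkyl one. The fallback sets out from lactol 12 (bypassing step 7 as well) and returns at 15. CSA (cat.) in MeOH at 0 °C should convert 12 into methyl acetal carbinol F4 with loss of the triethylsilyl group, since aryl silyl ethers are stable to acid. TMSOTf with i-Pr2NEt in CH2Cl2 should then eliminate methanol to the enol ether and silylate the carbinol, giving trimethylsilyl ether F5. K2CO3 in MeOH at 0 °C cleaves the alkyl trimethylsilyl ether without any acid.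

Third, step 13: phenoxide formed on desilylation may open the p-hydroxybenzylic ether or lactone C–O bond through a quinone methide, with epimerisation at C6 or C3. The fallback sets out from 22 and returns at 23. CsF with Ac2O in DMF should cleave the silyl ethers and trap each phenoxide as it forms, giving diacetate F6. NH4OAc in aqueous MeOH at rt (neutral aryl acetate cleavage) should then release the phenols.

**Further compounds**
F1 | step 12 | (4R)-4-[(S)-(3,5-dimethoxy-4-triisopropylsilyloxyphenyl)(triethylsilyloxy)methyl]oxolan-2-one | O=C1C[C@@H]([C@H](O[Si](CC)(CC)CC)c2cc(OC)c(O[Si](C(C)C)(C(C)C)C(C)C)c(OC)c2)CO1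
F2 | step 12 | 3-methoxy-4-(triisopropylsilyloxy)benzaldehyde | COc1cc(C=O)ccc1O[Si](C(C)C)(C(C)C)C(C)C
F3 | step 12 | (3S,4R)-3-[hydroxy(3-methoxy-4-triisopropylsilyloxyphenyl)methyl]-4-[(S)-(3,5-dimethoxy-4-triisopropylsilyloxyphenyl)(triethylsilyloxy)methyl]oxolan-2-one (carbinol epimers) | O=C1OC[C@H]([C@H](O[Si](CC)(CC)CC)c2cc(OC)c(O[Si](C(C)C)(C(C)C)C(C)C)c(OC)c2)[C@H]1C(O)c1ccc(O[Si](C(C)C)(C(C)C)C(C)C)c(OC)c1
F4 | step 8 | (S)-[(3R)-5-methoxyoxolan-3-yl](3,5-dimethoxy-4-triisopropylsilyloxyphenyl)methanol (anomers) | COC1C[C@@H]([C@H](O)c2cc(OC)c(O[Si](C(C)C)(C(C)C)C(C)C)c(OC)c2)CO1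
F5 | step 8 | {(S)-[(3R)-2,3-dihydrofuran-3-yl](3,5-dimethoxy-4-triisopropylsilyloxyphenyl)methoxy}trimethylsilane | C1=C[C@@H]([C@H](O[Si](C)(C)C)c2cc(OC)c(O[Si](C(C)C)(C(C)C)C(C)C)c(OC)c2)CO1
F6 | step 13 | (3S,3aR,6S,6aS)-3-(4-acetoxy-3,5-dimethoxyphenyl)-6-(4-acetoxy-3-methoxyphenyl)tetrahydro-1H,3H-furo[3,4-c]furan-1-one | COc1cc([C@H]2OC[C@H]3[C@@H]2C(=O)O[C@@H]3c2cc(OC)c(OC(C)=O)c(OC)c2)ccc1OC(C)=O
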